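The earlier runs and the new flask were generated by integration for an exercise, noise included.

A ratio opened the meeting. I, keeping these minutes, proposed dividing left-handed product by right-handed product over the south-west readings taken together, which gives 13.1. I called this the fork ratio: the odds that one molecule of product, as free catalyst makes it, comes out left-handed rather than right-handed. While little substrate has gone, it stands close to the selectivity factor.

| flask | left-handed substrate | right-handed substrate | partner | precatalyst | temperature | remark | time |
|---|---|---|---|---|---|---|---|
| east | 0.054 M | 0.054 M | 0.0594 M | 0.21 mM | 104 °C | run made earlier |  |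
| south-west | 0.054 M | 0.054 M | 0.0594 M | 0.86 mM | 112 °C | run made earlier |  |
| autumn | 0.054 M | 0.054 M | 0.0594 M | 0.43 mM | 115 °C |  | 6.0 min |
| dusk | 0.054 M | 0.054 M | 0.0594 M | 0.43 mM | 100 °C |  | 6.0 min |

- east (time / min: left-handed product / %, right-handed product / %, left-handed substrate / %): 0.833: 3.7, 0, 46.5; 1.50: 4.4, 0.1, 46.2; 3.00: 4.2, 0.1, 46.2; 6.00: 4.1, 0, 46.0; 15.0: 3.5, 0.4, 46.4
- south-west (time / min: left-handed product / %, right-handed product / %, left-handed substrate / %): 0.667: 13.6, 1.4, 36.9; 2.00: 13.6, 0.7, 36.4; 3.00: 14.4, 1.1, 36.4; 5.00: 14.0, 1.0, 36.5; 8.00: 13.7, 1.1, 36.6

(standard deviation of a reading: 0.3 percentage points)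

- free catalyst is single-handed; left-handed substrate and right-handed substrate are mirror images of each other, charged as a racemate, each of them at the stated concentration
- an excess is the difference of the two amounts in percent of their sum
- an excess is below zero if the other one leads

1. the flask that comes out highest in excess of left-handed product over right-handed product, or "all alike" when all lie within 1.5 percentage points (autumn / dusk / all alike)
2. excess of left-handed product over right-handed product at the end, autumn
3. excess of left-handed product over right-handed product at the end, dusk

Following one molecule through that fork, I said, the excess is the ratio less one over the ratio plus one, here 85.8%, and I gave autumn and dusk that same figure. Single south-west readings give ratios from 9.71 to 19.4. The east run offers no check, its right-handed readings running from 0% to 0.4% against a scatter of 0.3 percentage points. So I held that these runs cannot rank autumn at 115 °C against dusk at 100 °C, and I expected the two to lie within the margin of 1.5 points.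

The maker of the forecast disagreed: “Colder should be somewhat more selective”. The forecast stood at 86% (82% to 89%) for autumn and 89.5% (86% to 94%) for dusk, with dusk highest. We parted on dusk and on the ranking.

The flasks gave 89.5% in autumn and 88.8% in dusk, which counts as all alike.

    partner + free catalyst + left-handed substrate → free catalyst + left-handed product (k = 990 M⁻² s⁻¹, Ea = 45.0 kJ mol⁻¹)
    partner + free catalyst + right-handed substrate → free catalyst + right-handed product (k = 54.0 M⁻² s⁻¹, Ea = 40.0 kJ mol⁻¹)
    partner + precatalyst → free catalyst + spent reagent (k = 2.80 M⁻¹ s⁻¹, Ea = 68.0 kJ mol⁻¹)
    partner → decomposed reagent (k = 0.0100 s⁻¹, Ea = 112 kJ mol⁻¹)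
    partner + free catalyst → spent catalyst (k = 2.50 M⁻¹ s⁻¹, Ea = 49.0 kJ mol⁻¹)
    (constants at 100 °C)

At dusk's temperature the left-handed step's constant exceeds the right-handed step's by a factor of 18.3, and dusk's product ratio stands at 16.9, against the 13.1 read from the south-west run. Autumn's product ratio, 18.1, gives 89.5% by the fork rule, a lead over dusk of 0.70 points. The neighbour flask, autumn's recipe with 1.7 × 10⁻⁴ M of precatalyst, has a product ratio of 18.9 and an excess of 90.0%.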